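**Assumption:** electrophilic bromination of olivetol 5 is taken to follow the usual order of 5-alkylresorcinols, with the equivalent carbons C4 and C6 reacting before C2. Carbon dioxide is counted as numbered reactant 10 because its carbon becomes the carboxyl carbon of 12.

## The problem

Planaic acid 12 is a depside: two pentyl-substituted benzene rings that share no carbon–carbon bond and are joined only by an aryl ester between the C4 oxygen of ring A (the 2-methoxy-6-pentylbenzoic acid ring) and the carbonyl carbon of ring B (a 2,4-dimethoxy-6-pentylbenzoyl group). There is no stereocentre and no ring to build, since both arenes carry the oxygen pattern of olivetol, so the task is one of order and chemoselectivity. On ring A three things must be placed correctly: a methyl on the C2 oxygen, the acyl group on the C4 oxygen, and a free carboxyl on C1 between the C2 methoxyl and the C6 pentyl chain. The aryl ester is an activated ester that will not survive hydroxide, alkoxide or hard organometallic reagents, so the acid of ring A cannot be set free by saponification, and the electron-rich acid itself decarboxylates in hot mineral acid. Both rings are nucleophilic, ring B especially, so any electrophilic substitution on ring A must be finished before the halves are joined. The feature that opens the key step is that C1 of ring A carries nothing but the carboxyl carbon: with bromine in its place the molecule has a single carbon–halogen bond, which a low-valent nickel complex can enter at a potential that leaves the ester alone, so that carbon dioxide 10 can supply the missing carbon as the last act. That same carbon is, in the parent resorcinol, one of two equivalent positions between a hydroxyl and the pentyl chain, which is where an electrophile goes.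

## Retrosynthesis

**The carboxyl carbon.** The first cut is the bond between C1 of ring A and the carboxyl carbon of 12, which removes that carbon as carbon dioxide 10 and leaves the aryl bromide 9. Cutting the ester first would leave a hydroxy acid whose carboxyl must pass through the esterification as a benzyl ester or an aldehyde and be uncovered afterwards. Cutting the carbon–carbon bond removes the acid and every protecting group with it. Bromide 9 is neutral, has no acidic proton, and has the ester as its only electrophilic site. The forward reaction is a nickel-catalysed cathodic carboxylation that gives the magnesium carboxylate 11 and, after acid, 12. It must activate the carbon–bromine bond without reducing or cleaving the ester and without protonating the aryl nickel intermediate.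

**The methyl next to bromine.** In 9 the oxygen–methyl bond at C3 of the bromophenyl ring (the future C2 methoxyl of ring A) is cut to give phenol 8. The reverse order, methyl first and acyl second, would need a bromophenol whose two oxygens are already told apart, and the shortest regiochemically safe path to such a compound is a protecting-group relay of three steps. Methylating last lets the ester itself be the group that distinguishes the two oxygens. The forward reaction is a Williamson etherification with a base too weak to open the ester.

**The depside ester.** Phenol 8 is cut at the acyl carbon–oxygen bond into 4-bromo-5-pentylbenzene-1,3-diol 6 and acid chloride 7, which is made in the flask from acid 4. Diol 6 has two different hydroxyls. One is ortho to bromine, hydrogen-bonded to it and flanked by it. The other has only hydrogens as neighbours and lies para to bromine. A 2,6-disubstituted aroyl chloride under weak-base conditions should take the open one, as bulky silyl and acyl chlorides do with 4-bromoresorcinols. The forward reaction must give monoacylation at that oxygen.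

**The bromine.** Diol 6 is cut at the carbon–bromine bond to olivetol 5. Bromination belongs here because C4 and C6 of 5 are equivalent, so monobromination between a hydroxyl and the pentyl chain can give only one such product. Had one hydroxyl been methylated first, the electrophile would have to choose between the carbon para to hydroxyl and the carbon para to methoxyl. Both are flanked by the pentyl chain and are almost equally activated, so a mixture would be expected. After union of the two halves it would be too late, because ring B would be brominated first. The forward reaction must stop at the monobromide.

**Ring B.** Acid chloride 7 comes from acid 4, acid 4 from aldehyde 3 by oxidation, and 3 from commercial 1,3-dimethoxy-5-pentylbenzene 1 by formylation through iminium chloride 2. The bond cut is that between C1 of ring B and its carbonyl carbon. No sensitive group is present on this half, so classical formylation and oxidation suffice. Formylation must go to the carbon between a methoxyl and the pentyl chain, not to the one between the two methoxyls.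

## Roads not taken

**Alternative 1:** Biomimetic aldol folding of a polyketide chain.
- **Cut:** the C1–C6 bond of an olivetolate ring.
- **Forward key step:** benzyl 3,5,7-trioxododecanoate A1 would be treated with mild base and then acid, so that chain carbon 2 adds to the C7 ketone and dehydration with enolisation gives benzyl 2,4-dihydroxy-6-pentylbenzoate A2.
- **Use of A2:** one batch would feed both rings. One portion would be methylated on both hydroxyls and hydrogenolysed to acid 4. For ring A, the 4-hydroxyl of A2 would be protected, the chelated 2-hydroxyl methylated and the 4-hydroxyl released, giving benzyl 4-hydroxy-2-methoxy-6-pentylbenzoate A3. Acylation of A3 with 7 would give benzyl 4-[(2,4-dimethoxy-6-pentylbenzoyl)oxy]-2-methoxy-6-pentylbenzoate A4, and hydrogenolysis of A4 would give 12.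
- **Merits:** the carboxyl carbon of ring A is present from the start, and the ring substitution is fixed by the folding. No bromine and no site-selective acylation is needed, because A3 has a single free hydroxyl. The last step, hydrogenolysis of the benzyl ester A4 beside an aryl ester, is more reliable than an electrolysis.
- **Weak points:** A1 is a labile poly-β-carbonyl compound that needs polyanion chemistry to make. It can close in other modes (Claisen-type C-acylation, lactonisation to a pyrone). Ring A needs a protect–methylate–deprotect sequence because the hydroxyl to be methylated is the less reactive one. The total should be roughly twice the step count.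
- **Comparison:** this road is safer at the end. The chosen plan sets against it two purchased rings, no protecting group, about half the steps, and a stoichiometric fallback from the same bromide 9 if the electrolysis fails.

**Alternative 2:** Pyrone cycloaddition with loss of carbon dioxide.
- **Cut:** two ring carbon–carbon bonds of ring B.
- **Forward key step:** benzyl 4-methoxy-2-oxo-6-pentyl-2H-pyran-5-carboxylate A5 and 1,1-dimethoxyethene A6 would be heated. A (4+2) cycloaddition across C3 and C6 of A5 would be followed by extrusion of carbon dioxide 10 and loss of one acetal methoxyl to give benzyl 2,4-dimethoxy-6-pentylbenzoate A7. Hydrogenolysis of A7 would give acid 4.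
- **Merits:** the polarised pairing (nucleophilic methylene terminus of A6 to the ester-activated C6 of A5) fixes the substitution pattern of ring B without ambiguity. That is better than formylation of 1, which can give a minor isomer by attack between the methoxyls. The benzyl ester of A7 is removed under neutral conditions.
- **Weak points:** A5 has to be built in several steps, with its own O-methylation regiochemistry. A6 is moisture-sensitive and is used in excess. The sequence delivers only ring B, which is two steps from commercial 1, and leaves the real difficulty, the free acid of ring A beside the depside ester, untouched.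
- **Comparison:** it gains regiochemical purity on ring B. The chosen plan sets against that a two-step entry to 4 and an aldehyde 3 that should be easy to purify.

**Alternative 3:** Aryne carbomagnesiation and carboxylation.
- **Cut:** the aryl–pentyl and aryl–carboxyl bonds of ring B.
- **Forward key step:** 2-iodo-3,5-dimethoxyphenyl trifluoromethanesulfonate A8 would be treated with excess pentylmagnesium bromide A9. Iodine–magnesium exchange and loss of triflate would give 3,5-dimethoxybenzyne A10. A9 would add to A10 at the aryne carbon remote from the flanking methoxyl to give (2,4-dimethoxy-6-pentylphenyl)magnesium bromide A11, and quenching A11 with carbon dioxide 10 would give 2,4-dimethoxy-6-pentylbenzoic acid A12, which is the same compound as 4.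
- **Merits:** two bonds form in one flask, the acid A12 appears directly without an oxidant near the electron-rich ring, and the methoxyl next to the triple bond of A10 steers the addition. In those respects it equals or slightly betters steps 1 and 2.
- **Weak points:** A8 must itself be prepared by a regioselective iodination and a triflation. The pentyl chain is installed on a ring that can be bought with it in place. Addition of A9 to A10 competes with proton transfer and further exchange, and A11 can be lost to protonation before it meets carbon dioxide. Ring A is not addressed.
- **Comparison:** there is no saving in steps. The chosen plan keeps the carboxylation with carbon dioxide for C1 of ring A, where it removes a protecting group problem instead of duplicating a catalogue compound.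

Key step: step 6

## Route

Step 1
Reactants: 1 1,3-dimethoxy-5-pentylbenzene (olivetol dimethyl ether)
Product: 3 2,4-dimethoxy-6-pentylbenzaldehyde, via iminium chloride 2 (not isolated)
Conditions: POCl3, DMF, 0 °C to 70 °C; then ice-water, rt
Reagents that add atoms: N,N-dimethylformamide, CN(C)C=O (formyl carbon); water, O (carbonyl oxygen)
Why: Vilsmeier–Haack formylation; the chloroiminium ion should attack C4 (equivalent to C6), para to one methoxyl and ortho to the other, in preference to the more crowded C2 between the two methoxyls, and iminium salt 2 is hydrolysed on aqueous work-up. Any isomeric aldehyde from attack at C2 should be removable by chromatography.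

Step 2
Reactants: 3 2,4-dimethoxy-6-pentylbenzaldehyde
Product: 4 2,4-dimethoxy-6-pentylbenzoic acid
Conditions: NaClO2, NaH2PO4, 2-methyl-2-butene (excess), t-BuOH/H2O, 0 °C to rt
Reagents that add atoms: sodium chlorite, [Na+].[O-]Cl=O
Why: Pinnick oxidation of an aromatic aldehyde; the buffered chlorite oxidises only the formyl group, and the alkene scavenger should take up the hypochlorous acid before it can chlorinate the electron-rich ring.

Step 3
Reactants: 5 olivetol (5-pentylbenzene-1,3-diol)
Product: 6 4-bromo-5-pentylbenzene-1,3-diol
Conditions: NBS (1.0 equiv, slow addition), MeCN, −30 °C to 0 °C
Reagents that add atoms: N-bromosuccinimide, O=C1CCC(=O)N1Br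
Why: Electrophilic aromatic bromination; C4 and C6 are equivalent by symmetry and each is ortho to one hydroxyl and para to the other, so they should react before C2, and the first bromine lowers the reactivity enough for the reaction to be held at the monobromide with one equivalent in the cold.

Step 4
Reactants: 4 2,4-dimethoxy-6-pentylbenzoic acid; 6 4-bromo-5-pentylbenzene-1,3-diol
Product: 8 4-bromo-3-hydroxy-5-pentylphenyl 2,4-dimethoxy-6-pentylbenzoate, via acid chloride 7 (not isolated)
Conditions: 4, (COCl)2, DMF (cat.), CH2Cl2, 0 °C to rt, evaporate; then added slowly to 6 (1.5 equiv), pyridine, 4-(dimethylamino)pyridine (cat.), CH2Cl2, −20 °C to rt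
Reagents that add atoms: none
Why: Acid chloride formation followed by site-selective acylation of a phenol through the acylpyridinium ion; the 2,6-disubstituted aroyl group should go to the hydroxyl para to bromine, which has only hydrogens as neighbours, and not to the hydroxyl that is flanked by and hydrogen-bonded to bromine. Weak base keeps both hydroxyls un-ionised so that the more acidic ortho-bromo hydroxyl gains no advantage, and the excess of cheap diol 6 suppresses double acylation.

Step 5
Reactants: 8 4-bromo-3-hydroxy-5-pentylphenyl 2,4-dimethoxy-6-pentylbenzoate
Product: 9 4-bromo-3-methoxy-5-pentylphenyl 2,4-dimethoxy-6-pentylbenzoate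
Conditions: MeI (excess), K2CO3, acetone, rt
Reagents that add atoms: iodomethane, CI
Why: Williamson ether synthesis on an acidic ortho-bromophenol; carbonate in acetone is enough to form the phenoxide, excess iodomethane traps it quickly, and the ester carbonyl is shielded by the two ortho substituents of ring B against acyl transfer.

Step 6
Reactants: 9 4-bromo-3-methoxy-5-pentylphenyl 2,4-dimethoxy-6-pentylbenzoate; 10 carbon dioxide
Product: 12 planaic acid (4-[(2,4-dimethoxy-6-pentylbenzoyl)oxy]-2-methoxy-6-pentylbenzoic acid), via magnesium carboxylate 11 (not isolated)
Conditions: NiBr2(2,2'-bipyridine) (10 mol %), 2,2'-bipyridine (20 mol %), Bu4NBF4 (0.1 M), dry DMF, CO2 (1 atm), Mg rod anode, carbon-fibre cathode, undivided cell, constant current, 0 to 20 °C; then cold 1 M HCl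
Reagents that add atoms: carbon dioxide, O=C=O
Why: Nickel-catalysed electroreductive carboxylation of an aryl halide with CO2 at a sacrificial magnesium anode, a known reaction type for aryl bromides. The cathode reduces the divalent nickel bipyridine complex to zerovalent nickel, which inserts into the only carbon–bromine bond of 9; one-electron reduction of the divalent aryl nickel bromide gives a monovalent aryl nickel species that adds to CO2, and a further electron releases the carboxylate and returns zerovalent nickel. Magnesium ions from the anode pair with the carboxylate to give salt 11, which is not reduced further and is protonated to 12 on cold acidic work-up. No ring is closed and no stereocentre is formed; the single new bond joins C1 of ring A to the carbon of CO2. The step needs chemoselectivity for carbon–bromine activation over reduction or cleavage of the aryl ester and over protonation of the aryl nickel intermediate. The first is secured because the nickel mediator works at a potential well short of that at which an aryl benzoate accepts an electron, because the medium holds no hydroxide, alkoxide or amine, and because the ester carbonyl is shielded by the two ortho groups of ring B. The second is secured by a rigorously dry, CO2-saturated cell; the two groups ortho to C1 slow oxidative addition but also block biaryl homocoupling. Site selectivity is not in question, since 9 carries one bromine.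

## Compound list

1 | 1,3-dimethoxy-5-pentylbenzene (olivetol dimethyl ether) | CCCCCc1cc(OC)cc(OC)c1 | starting material
2 | N-[(2,4-dimethoxy-6-pentylphenyl)methylidene]-N-methylmethanaminium chloride | CCCCCc1cc(OC)cc(OC)c1C=[N+](C)C.[Cl-] | intermediate
3 | 2,4-dimethoxy-6-pentylbenzaldehyde | CCCCCc1cc(OC)cc(OC)c1C=O | intermediate
4 | 2,4-dimethoxy-6-pentylbenzoic acid | CCCCCc1cc(OC)cc(OC)c1C(=O)O | intermediate
5 | olivetol (5-pentylbenzene-1,3-diol) | CCCCCc1cc(O)cc(O)c1 | starting material
6 | 4-bromo-5-pentylbenzene-1,3-diol | CCCCCc1cc(O)cc(O)c1Br | intermediate
7 | 2,4-dimethoxy-6-pentylbenzoyl chloride | CCCCCc1cc(OC)cc(OC)c1C(=O)Cl | intermediate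
8 | 4-bromo-3-hydroxy-5-pentylphenyl 2,4-dimethoxy-6-pentylbenzoate | CCCCCc1cc(OC(=O)c2c(CCCCC)cc(OC)cc2OC)cc(O)c1Br | intermediate
9 | 4-bromo-3-methoxy-5-pentylphenyl 2,4-dimethoxy-6-pentylbenzoate | CCCCCc1cc(OC(=O)c2c(CCCCC)cc(OC)cc2OC)cc(OC)c1Br | intermediate
10 | carbon dioxide | O=C=O | starting material
11 | magnesium bis{4-[(2,4-dimethoxy-6-pentylbenzoyl)oxy]-2-methoxy-6-pentylbenzoate} | CCCCCc1cc(OC(=O)c2c(CCCCC)cc(OC)cc2OC)cc(OC)c1C(=O)[O-].CCCCCc1cc(OC(=O)c2c(CCCCC)cc(OC)cc2OC)cc(OC)c1C(=O)[O-].[Mg+2] | intermediate
12 | planaic acid (4-[(2,4-dimethoxy-6-pentylbenzoyl)oxy]-2-methoxy-6-pentylbenzoic acid) | CCCCCc1cc(OC(=O)c2c(CCCCC)cc(OC)cc2OC)cc(OC)c1C(=O)O | target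

## Step count and risks

Total step count: 6. Longest linear sequence: 5 steps (steps 1, 2, 4, 5 and 6 from compound 1); the branch from olivetol 5 is 4 steps (3, 4, 5, 6).

**Step 6 (key step).**
- Risk: protonation of the aryl nickel intermediate before it meets CO2, with net loss of bromine. Slow oxidative addition at the doubly flanked C1 and any water in the cell favour this.
- Second risk: reductive or nucleophilic cleavage of the depside ester if the cathode potential drifts negative once the catalyst is starved of substrate.
- Fallback, replacing catalytic electroreduction by stoichiometric halogen–metal exchange: it sets out from 9. Bromine–magnesium exchange with i-PrMgCl·LiCl in THF at −15 °C to room temperature should give {4-[(2,4-dimethoxy-6-pentylbenzoyl)oxy]-2-methoxy-6-pentylphenyl}magnesium chloride F1. The ortho methoxyl should assist the exchange and the shielded 2,6-disubstituted aroyl ester should tolerate it. Gaseous carbon dioxide 10 should convert F1 into chloromagnesium 4-[(2,4-dimethoxy-6-pentylbenzoyl)oxy]-2-methoxy-6-pentylbenzoate F2, and cold dilute HCl then frees the acid, so that the route is rejoined at 12.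

**Step 4.**
- Risk: loss of site selectivity between the two hydroxyls of 6, or double acylation. The hydroxyl next to bromine is the more acidic and becomes the better nucleophile wherever it is deprotonated, and an electron-rich aroyl chloride can react through a small acylium-like species that feels little steric difference.
- Fallback, a silyl relay in place of direct selective acylation: it sets out from 6. i-Pr3SiCl and imidazole in CH2Cl2 at 0 °C should silylate the open hydroxyl to give 2-bromo-3-pentyl-5-{[tri(propan-2-yl)silyl]oxy}phenol F3. MeI and K2CO3 in acetone should then give (4-bromo-3-methoxy-5-pentylphenoxy)tri(propan-2-yl)silane F4. Bu4NF buffered with AcOH in THF at 0 °C should free 4-bromo-3-methoxy-5-pentylphenol F5. Acylation of F5 with 7, prepared from 4 and (COCl)2 as in step 4 (pyridine, catalytic 4-(dimethylamino)pyridine), is then unambiguous and rejoins the route at 9, bypassing 8 and step 5.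
- Cost and gain: the relay is two steps longer. The selective step is run on inexpensive material with a reagent class for which the steric preference is well established, and the methylation no longer has an ester in the molecule.

**Step 3.**
- Risk: over-bromination at both C4 and C6 and some attack at C2, because the free resorcinol is very reactive.
- Fallback, bromination at the ether stage: it sets out from 1. NBS in MeCN at 0 °C should give 2-bromo-1,5-dimethoxy-3-pentylbenzene F6, since the less activated ring is easier to stop at one bromine and the position between the methoxyls is disfavoured. BBr3 (excess) in CH2Cl2 (−78 °C to rt) then removes both methyl groups, and aqueous work-up rejoins the route at 6.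

**Step 2.**
- Risk: chlorination of the electron-rich ring by hypochlorous acid set free in the oxidation, if the scavenger is outrun.
- Fallback, carboxylation instead of oxidation: it sets out from 1 and passes through 2-bromo-1,5-dimethoxy-3-pentylbenzene F6, made with NBS as in the fallback to step 3. Bromine–lithium exchange with n-BuLi in THF at −78 °C should give (2,4-dimethoxy-6-pentylphenyl)lithium F7. Carbon dioxide 10 should convert it into lithium 2,4-dimethoxy-6-pentylbenzoate F8, and aqueous HCl rejoins the route at 4, with no oxidant and without aldehyde 3.

## Further compounds

F1 | step 6 | {4-[(2,4-dimethoxy-6-pentylbenzoyl)oxy]-2-methoxy-6-pentylphenyl}magnesium chloride | CCCCCc1cc(OC(=O)c2c(CCCCC)cc(OC)cc2OC)cc(OC)c1[Mg]Cl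
F2 | step 6 | chloromagnesium 4-[(2,4-dimethoxy-6-pentylbenzoyl)oxy]-2-methoxy-6-pentylbenzoate | CCCCCc1cc(OC(=O)c2c(CCCCC)cc(OC)cc2OC)cc(OC)c1C(=O)[O-].[Mg+2].[Cl-]
F3 | step 4 | 2-bromo-3-pentyl-5-{[tri(propan-2-yl)silyl]oxy}phenol | CCCCCc1cc(O[Si](C(C)C)(C(C)C)C(C)C)cc(O)c1Br
F4 | step 4 | (4-bromo-3-methoxy-5-pentylphenoxy)tri(propan-2-yl)silane | CCCCCc1cc(O[Si](C(C)C)(C(C)C)C(C)C)cc(OC)c1Br
F5 | step 4 | 4-bromo-3-methoxy-5-pentylphenol | CCCCCc1cc(O)cc(OC)c1Br
F6 | step 3 | 2-bromo-1,5-dimethoxy-3-pentylbenzene | CCCCCc1cc(OC)cc(OC)c1Br
F7 | step 2 | (2,4-dimethoxy-6-pentylphenyl)lithium | [Li]c1c(CCCCC)cc(OC)cc1OC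
F8 | step 2 | lithium 2,4-dimethoxy-6-pentylbenzoate | CCCCCc1cc(OC)cc(OC)c1C(=O)[O-].[Li+]
A1 | alternative 1 | benzyl 3,5,7-trioxododecanoate | CCCCCC(=O)CC(=O)CC(=O)CC(=O)OCc1ccccc1
A2 | alternative 1 | benzyl 2,4-dihydroxy-6-pentylbenzoate (benzyl olivetolate) | CCCCCc1cc(O)cc(O)c1C(=O)OCc1ccccc1
A3 | alternative 1 | benzyl 4-hydroxy-2-methoxy-6-pentylbenzoate | CCCCCc1cc(O)cc(OC)c1C(=O)OCc1ccccc1
A4 | alternative 1 | benzyl 4-[(2,4-dimethoxy-6-pentylbenzoyl)oxy]-2-methoxy-6-pentylbenzoate | CCCCCc1cc(OC(=O)c2c(CCCCC)cc(OC)cc2OC)cc(OC)c1C(=O)OCc1ccccc1
A5 | alternative 2 | benzyl 4-methoxy-2-oxo-6-pentyl-2H-pyran-5-carboxylate | CCCCCC1=C(C(=O)OCc2ccccc2)C(OC)=CC(=O)O1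
A6 | alternative 2 | 1,1-dimethoxyethene | COC(=C)OC
A7 | alternative 2 | benzyl 2,4-dimethoxy-6-pentylbenzoate | CCCCCc1cc(OC)cc(OC)c1C(=O)OCc1ccccc1
A8 | alternative 3 | 2-iodo-3,5-dimethoxyphenyl trifluoromethanesulfonate | COc1cc(OC)c(I)c(OS(=O)(=O)C(F)(F)F)c1
A9 | alternative 3 | pentylmagnesium bromide | CCCCC[Mg]Br
A10 | alternative 3 | 3,5-dimethoxybenzyne (1,2-didehydro-3,5-dimethoxybenzene) | COC1=CC(OC)=CC#C1
A11 | alternative 3 | (2,4-dimethoxy-6-pentylphenyl)magnesium bromide | CCCCCc1cc(OC)cc(OC)c1[Mg]Br
A12 | alternative 3 | 2,4-dimethoxy-6-pentylbenzoic acid (identical with 4) | CCCCCc1cc(OC)cc(OC)c1C(=O)O
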